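The readings stem from a simulated flask on assumed constants; noise was put on by code.

The delta run is charged with 0.800 M substrate and 0.170 M partner and is given 120 s, and the reckoning here concerns how far it gets.

| setting | zeta | eta | theta | delta |
|---|---|---|---|---|
| substrate | 0.800 M | 0.320 M | 0.800 M | 0.800 M |
| partner | 0.800 M | 0.320 M | 0.400 M | 0.170 M |
| free catalyst | 0.0240 M | 0.0240 M | 0.0240 M | 0.0240 M |
| time |  |  |  | 120 s |

| run | time / s | [product] / M |
|---|---|---|
| zeta run | 4.8 | 0.0363 |
| zeta run | 8.2 | 0.0618 |
| zeta run | 14 | 0.1061 |
| zeta run | 24 | 0.1736 |
| zeta run | 41 | 0.2802 |
| zeta run | 70 | 0.4267 |
| zeta run | 120 | 0.5973 |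
| eta run | 4.8 | 0.0112 |
| eta run | 8.2 | 0.0293 |
| eta run | 14 | 0.0457 |
| eta run | 24 | 0.0821 |
| eta run | 41 | 0.1210 |
| eta run | 70 | 0.1889 |
| eta run | 120 | 0.2518 |
| theta run | 4.8 | 0.0343 |
| theta run | 8.2 | 0.0560 |
| theta run | 14 | 0.0994 |
| theta run | 24 | 0.1599 |
| theta run | 41 | 0.2489 |
| theta run | 70 | 0.3514 |
| theta run | 120 | 0.3987 |

(readings scatter by 0.002 M)

- the exponent of [substrate] in the starting rate at the charge of the zeta run (at the point where two percent of the substrate have become product) (one fixed amount of product, the same in the runs compared)
- the exponent of [partner] in the starting rate at the charge of the zeta run (at the point where two percent of the substrate have become product)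
- the eta run starts with 0.480 M less of substrate and of partner than the zeta run, and with no product. Compared where both hold the same amount of substrate, once fifteen percent of what the eta run was charged with has turned into product, is the eta run faster, slower or alike (within a tenth)?
- product in the delta run at 120 s, as a share of the substrate charged

- Overall: substrate + partner -> product, with free catalyst as catalyst.
- Constant volume, constant temperature.
- A reading of a species includes what of it is bound.
- An order is taken over about fifteen percent of the charge, up and down.

From above, the bound is a matter of counting. Each product takes one substrate and one partner, so the best fate of a partner molecule is to end as product. Partner is the limiting reagent of the delta run, with 0.170 M against 0.800 M of substrate. The delta run therefore stands under 21.2%, its ceiling share, the partner charged over the substrate charged.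

From below, the theta run serves as a measure. By its reading at 24 s it still holds 0.240 M of partner, bound forms counted, more than the delta charge. At 120 s the theta reading leaves 0.00130 M, which is less than the scatter. The theta run thus covers the whole way down from the delta charge of partner within 96.0 s, and the delta run has 120 s.

Each product takes one substrate and one partner, so, reckoned by product made, the excess of substrate is 0.630 M in the delta run and 0.400 M in the theta run. At a like level of partner, the delta run therefore holds more substrate. That should not slow it: at 14 s the zeta run reads 0.1061 M and the eta run, with less substrate and less partner, reads 0.0457 M, while the theta run, with half the partner of the zeta run, reads 0.0994 M. Allowing two scatters on the theta reading, the floor I set for the delta run is 20.6%. With 24.0 s to spare, my own reckoning sits at the ceiling.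

The forecast gives 0.62 and 0.08 for the orders, alike for the eta comparison and 21.2% for the delta run, inside the bracket, saying “the 0.170 M partner is used up within about 70 s”.

The flask gives 21.2% for the delta run, with orders 0.89 in substrate and −0.10 in partner, and the eta run alike against the zeta run at a rate ratio of 1.0.

    free catalyst + substrate → loaded catalyst + by-product (0.8410 M⁻¹ s⁻¹)
    loaded catalyst + partner → product + free catalyst (4.620 M⁻¹ s⁻¹)
    substrate + partner ⇌ idle substrate-reagent adduct, settled at all times (0.8010 M⁻¹)
    free catalyst + impurity → spent catalyst

The pairing of substrate and partner to idle substrate-reagent adduct makes no difference to the delta figure. Against its ceiling of 21.2%, the delta run stands at 21.2%. The same rule gives the theta run a ceiling share of 50.0%, and at 120 s its reading stands at 49.8% of the substrate charged.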